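The runs are simulated with constants of no real substance, noise included.

Early in the noon flask the target climbs to 8.6% of the substrate at 4.00 min, and from 20.0 min on the readings stand still within their scatter.

common to all: substrate 0.094 M; coupling partner 0.103 M; free catalyst 0.94 mM; impurity 0.95 mM

| charge | capture agent | temperature | remark | time |
|---|---|---|---|---|
| noon | 4.7 mM | −20 °C | the very flask that is asked about, followed so far |  |
| spring | 3.1 mM | −25 °C | run made earlier |  |
| flask | 4.70 mM | −20 °C |  | 50 min |

- noon (time / min: target / %): 4.00: 8.6; 10.0: 12.1; 20.0: 14.1; 30.0: 14.2; 40.0: 14.3
- spring (time / min: target / %): 2.00: 4.1; 5.00: 7.1; 10.0: 9.0; 15.0: 10.6; 20.0: 10.5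

(scatter of a reading: 1 percentage point)

- Thursday's: at 50 min add free catalyst, 100% of the amount charged, then wait 50 min
- Saturday's: at 50 min add coupling partner, 50.0% of the amount charged, then wait 50 min
- Monday's: at 50 min take out 90% of the target then present, then wait 50 min
- Sunday's: at 50 min raise the temperature by 10 K, then wait 50 min
- Wednesday's: change nothing and wait 50 min more

1. target, in percent of the substrate first charged, at 50 min
2. the option that brings most further target ("none" if no option brings more than 2 percentage points) (Thursday's / Saturday's / Monday's / Sunday's / Wednesday's / none)
3. target present, with what was taken out counted in, in percent of the substrate first charged, after Sunday's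
4. target present, with what was taken out counted in, in percent of the substrate first charged, after Wednesday's

- percentages count the substrate that a species holds: one self-condensation product counts as two
- removed target is counted in
- the numbers in the tables scatter by 1 percentage point (one standard deviation)
- reactions considered so far: coupling partner + catalyst intermediate B <-> catalyst intermediate C; catalyst intermediate A + capture agent -> trapped intermediate; free catalyst + impurity -> spent catalyst; 2 substrate -> self-condensation product; substrate + free catalyst -> catalyst intermediate A; catalyst intermediate A -> catalyst intermediate B; catalyst intermediate C -> free catalyst + target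
- additions bring no volume worth counting

Built up one process at a time, the noon flask starts as a bare round: substrate takes free catalyst to catalyst intermediate A, A goes on to B, B takes coupling partner to C, and C gives target and free catalyst back. By itself this round ends on the substrate, the limiting reagent, since more coupling partner than substrate is charged. Self-condensation comes next. It takes substrate without catalyst and lowers that ceiling, but its rate falls with [substrate]^2, a fading loss, and the readings show an edge.

Then come the exits of the catalyst. The noon flask holds about as much impurity as free catalyst, and capture agent at 5.00 times the free catalyst. Each exit closes a round for good, which turns the stop into a count. The plateau, 14.2% as a mean of readings, makes 14.2 target per catalyst charged. This is the turnover budget, the turnover number read from the plateau.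

The spring flask, colder and with less capture agent, was followed to 20.0 min, and its last readings, 10.6% and 10.5%, aren't taken here as a finished budget.

The rule is target = budget × [catalyst] / [substrate charged], capped by the substrate present. This reckoning therefore keeps the noon flask at 14.2% at 50 min, and the options that bring no catalyst add nothing. Thursday's buys up to 14.2%, provided that much substrate remains, which the readings don't show.

The forecast gives 14.2% at 50 min, 14.4% after Sunday's and 14.3% after Wednesday's, and it chooses Thursday's: “Only fresh catalyst helps: capture agent remains, but substrate should too, so I expect a second burst of similar size.”

    coupling partner + catalyst intermediate B ⇌ catalyst intermediate C (K = 12.0 /M, k = 93.0 /M/min, Ea = 41.0 kJ/mol, ΔH = 1.00 kJ/mol)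
    catalyst intermediate A + capture agent → trapped intermediate (k = 17.0 /M/min, Ea = 38.0 kJ/mol)
    free catalyst + impurity → spent catalyst (k = 2900 /M/min, Ea = 41.0 kJ/mol)
    2 substrate → self-condensation product (k = 0.890 /M/min, Ea = 53.0 kJ/mol)
    substrate + free catalyst → catalyst intermediate A (k = 420 /M/min, Ea = 46.0 kJ/mol)
    catalyst intermediate A → catalyst intermediate B (k = 5.80 /min, Ea = 67.0 kJ/mol)
    catalyst intermediate C → free catalyst + target (k = 93.0 /min, Ea = 68.0 kJ/mol)
    (constants at −20 °C)

The noon flask gives 12.8% at 50 min, 12.8% after Sunday's and 12.8% after Wednesday's. Thursday's gains 9.5 percentage points, with 10% of the substrate left beforehand, less than the budget's 14.2%. At the start, free catalyst goes to catalyst intermediate A 14 times as fast as to spent catalyst, which stands beside the budget of 14.2. By 50.0 min, 82.7% of the catalyst is spent and 17.3% trapped. For the neighbour charged with 2.4 × 10⁻⁴ M of impurity, the budget scaled by [impurity] gives 56.2, a ceiling of 56.2%. That neighbour reaches 38.1%, with 1.2% of its substrate left and 21.0% of its catalyst still free.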